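**Assumption:** the target is natural (R)-α-tocotrienol (2R, 3'E, 7'E), and all-trans geranylgeraniol and trimethylhydroquinone are bought. This route is a paper design; none of it has been run.

## Retrosynthetic overview

1. The obvious chroman + farnesyl disconnection (Trolox-type aldehyde/sulfone plus Wittig/Julia) is not used. The pyran ring is the only ring made, and it is made last; the benzene ring is bought.
2. α-Tocotrienol ⇒ (R)-α-tocotrienolquinone: reductive ring closure forms the aryl C8a–O1 bond from the tertiary alcohol, so the C2–O bond is never broken (retention).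
3. Quinone ⇒ hydroquinone dimethyl ether (CAN unmasking).
4. Dimethyl ether ⇒ aryl Grignard (C9 unit from trimethylhydroquinone) + C20 hydroxy tosylate (C4–C4a sp2–sp3 coupling).
5. Hydroxy tosylate ⇒ geranylgeraniol: Sharpless epoxidation sets the only stereocentre on the intact C20 chain; Red-Al opening at C2 gives the tertiary carbinol. Geranylgeraniol C1/C2/C3 become chroman C4/C3/C2.

## Route

**Step 1**
Reactants: 1, 2,3,5-trimethylhydroquinone
Product: 2, 1,4-dimethoxy-2,3,5-trimethylbenzene
Conditions: MeI, K2CO3, acetone, reflux, N2
Reagents that add atoms: iodomethane, CI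
Why: Williamson O-methylation of both phenols; masks the hydroquinone for Grignard chemistry and allows later oxidative unmasking to the quinone.

**Step 2**
Reactants: 2, 1,4-dimethoxy-2,3,5-trimethylbenzene
Product: 3, 1-bromo-2,5-dimethoxy-3,4,6-trimethylbenzene
Conditions: NBS, MeCN, 0 °C → rt, dark
Reagents that add atoms: N-bromosuccinimide, O=C1CCC(=O)N1Br
Why: Electrophilic aromatic bromination at the only free ring position; polar, dark conditions avoid benzylic bromination.

**Step 3**
Reactants: 4, (2E,6E,10E)-geranylgeraniol
Product: 5, (2R,3R)-2,3-epoxygeranylgeraniol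
Conditions: Ti(OiPr)4 (10 mol %), D-(−)-DIPT (12 mol %), t-BuOOH (decane), 4 Å MS, CH2Cl2, −20 °C
Reagents that add atoms: tert-butyl hydroperoxide, CC(C)(C)OO
Why: Sharpless asymmetric epoxidation is directed by the allylic OH, so only the C2=C3 alkene reacts; D-(−)-tartrate gives the (2R,3R) epoxide (mirror of the L-(+)-tartrate/geraniol → (2S,3S) case), which fixes the future chroman C2 as R (typically about 90–95% ee for this substrate class).

**Step 4**
Reactants: 5, (2R,3R)-2,3-epoxygeranylgeraniol
Product: 6, (3R,6E,10E)-3,7,11,15-tetramethylhexadeca-6,10,14-triene-1,3-diol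
Conditions: Red-Al, THF, 0 °C → rt; Rochelle salt work-up
Reagents that add atoms: none
Why: Alkoxyaluminate-directed intramolecular hydride delivery opens the 2,3-epoxy alcohol at C2 (also the less hindered carbon) to the 1,3-diol; the C3–O bond is untouched, so the tertiary carbinol stays R.

**Step 5**
Reactants: 6, the (R)-1,3-diol
Product: 7, (3R,6E,10E)-3-hydroxy-3,7,11,15-tetramethylhexadeca-6,10,14-trien-1-yl 4-methylbenzenesulfonate
Conditions: TsCl (1.1 equiv), Et3N, DMAP (cat.), CH2Cl2, 0 °C
Reagents that add atoms: p-toluenesulfonyl chloride, Cc1ccc(cc1)S(=O)(=O)Cl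
Why: Chemoselective sulfonylation of the primary over the tertiary alcohol.

**Step 6**
Reactants: 3, 1-bromo-2,5-dimethoxy-3,4,6-trimethylbenzene (3 equiv, converted in situ to the aryl Grignard); 7, the (R)-hydroxy tosylate
Product: 8, (3R,6E,10E)-1-(2,5-dimethoxy-3,4,6-trimethylphenyl)-3,7,11,15-tetramethylhexadeca-6,10,14-trien-3-ol
Conditions: 3, Mg, THF, reflux; then 7, Li2CuCl4 (5 mol %), THF, −20 °C → rt
Reagents that add atoms: none
Why: Copper-catalysed Kochi–Schlosser coupling of an aryl Grignard with a primary tosylate forms the C4–C4a bond; the first equivalent of Grignard only deprotonates the tertiary OH (magnesium alkoxides are tolerated, as with bromo-alcohols), and the stereocentre is not involved.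

**Step 7**
Reactants: 8, the dimethoxyarene carbinol
Product: 9, (R)-α-tocotrienolquinone, 2-[(3R,6E,10E)-3-hydroxy-3,7,11,15-tetramethylhexadeca-6,10,14-trien-1-yl]-3,5,6-trimethylcyclohexa-2,5-diene-1,4-dione
Conditions: CAN (2.5 equiv), MeCN–H2O (3:1), 0 °C, 20 min
Reagents that add atoms: water, O
Why: CAN oxidative demethylation of a p-dimethoxyarene to the p-quinone; the electron-rich pentasubstituted arene is oxidised far more readily than isolated trisubstituted alkenes, and this quinone is the known CAN oxidation product of α-tocotrienol, so it survives the conditions.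

**Step 8**
Reactants: 9, (R)-α-tocotrienolquinone
Product: 10, (R)-α-tocotrienol (target)
Conditions: L-ascorbic acid (10 equiv), 0.5 M aq. H3PO4–THF (1:3), degassed, 50 °C, dark
Reagents that add atoms: none
Why: Acid-promoted reductive cyclisation of a γ-hydroxyalkyl-p-quinone (the tocopherolquinone → tocopherol ring closure): the tertiary OH adds to the adjacent quinone C=O to give the six-membered cyclic hemiketal, which ionises to the stabilised phenoxonium ion and is reduced by ascorbate to the chromanol, so the C2–O bond is never broken and R is retained; the acid is kept mild (about pH 2) to disfavour SN1 ionisation of the carbinol and protonation of the chain alkenes.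

## Compound list

1 | 2,3,5-trimethylhydroquinone | Cc1cc(O)c(C)c(C)c1O | starting material
2 | 1,4-dimethoxy-2,3,5-trimethylbenzene | COc1cc(C)c(OC)c(C)c1C | intermediate
3 | 1-bromo-2,5-dimethoxy-3,4,6-trimethylbenzene | COc1c(C)c(C)c(OC)c(C)c1Br | intermediate
4 | (2E,6E,10E)-geranylgeraniol | CC(C)=CCC/C(C)=C/CC/C(C)=C/CC/C(C)=C/CO | starting material
5 | [(2R,3R)-3-methyl-3-[(3E,7E)-4,8,12-trimethyltrideca-3,7,11-trien-1-yl]oxiran-2-yl]methanol | CC(C)=CCC/C(C)=C/CC/C(C)=C/CC[C@@]1(C)O[C@@H]1CO | intermediate
6 | (3R,6E,10E)-3,7,11,15-tetramethylhexadeca-6,10,14-triene-1,3-diol | CC(C)=CCC/C(C)=C/CC/C(C)=C/CC[C@@](C)(O)CCO | intermediate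
7 | (3R,6E,10E)-3-hydroxy-3,7,11,15-tetramethylhexadeca-6,10,14-trien-1-yl tosylate | CC(C)=CCC/C(C)=C/CC/C(C)=C/CC[C@@](C)(O)CCOS(=O)(=O)c1ccc(C)cc1 | intermediate
8 | (3R,6E,10E)-1-(2,5-dimethoxy-3,4,6-trimethylphenyl)-3,7,11,15-tetramethylhexadeca-6,10,14-trien-3-ol | CC(C)=CCC/C(C)=C/CC/C(C)=C/CC[C@@](C)(O)CCc1c(C)c(OC)c(C)c(C)c1OC | intermediate
9 | (R)-α-tocotrienolquinone | CC(C)=CCC/C(C)=C/CC/C(C)=C/CC[C@@](C)(O)CCC1=C(C)C(=O)C(C)=C(C)C1=O | intermediate
10 | (R)-α-tocotrienol, (2R)-2,5,7,8-tetramethyl-2-[(3E,7E)-4,8,12-trimethyltrideca-3,7,11-trien-1-yl]chroman-6-ol | CC(C)=CCC/C(C)=C/CC/C(C)=C/CC[C@]1(C)CCc2c(C)c(O)c(C)c(C)c2O1 | target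

## Summary

**Total steps:** 8.
**Longest linear sequence:** 6 (steps 3–8, from geranylgeraniol).

**Three steps most likely to fail:**

1. **Step 8 (reductive ring closure).** Mild acid may be too slow, while stronger acid risks chain-alkene damage or partial SN1 racemisation. Fallback: abandon the quinone closure and form O1–C8a by Pd-catalysed intramolecular C–O coupling of the tertiary alcohol onto an aryl bromide (Buchwald-type etherification, retention by construction). This needs a silyl-protected 4-bromo-3-iodo-2,5,6-trimethylphenol as the arene partner, joined to the chain selectively at C–I, then TBAF.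

2. **Step 6 (hindered aryl Grignard with a hydroxy tosylate).** Coupling may be slow, or attack at sulfur or oxetane formation may compete. Fallback: reverse the polarity with a B-alkyl Suzuki coupling. Convert epoxy alcohol 5 into (R)-geranyllinalool (I2/PPh3/imidazole, then Zn), hydroborate its vinyl group with 9-BBN (selective for the monosubstituted alkene), and couple with aryl bromide 3 (Pd/SPhos, K3PO4) to reach 8.

3. **Step 3 (enantiopurity ceiling of about 90–95% ee, with no crystalline intermediate downstream).** Fallback: add a biocatalytic polish, a lipase-catalysed acylative kinetic resolution of epoxy alcohol 5 (lipase PS, vinyl acetate) to remove the minor enantiomer before Red-Al opening.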